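The numbers in the tables are calculated with constants of no real substance.

**The pitfall.** A single exponential does not describe the substrate in the larch run, which is the flask asked about. Its rate is 0.441 h⁻¹ over the first 3.00 h, then 0.319 h⁻¹ up to 8.00 h, which is slower. I take the substrate step as first order in substrate and in coupling partner.

- larch: substrate 0.21 M; coupling partner 1.8 equiv; the very flask that is asked about, followed so far
- flask: substrate 0.21 M; coupling partner 1.80 equiv; time 4.0 d

larch run (percent of the substrate charged)

| time / h | target / % | substrate / % |
|---|---|---|
| 3.00 | 19.9 | 26.6 |
| 8.00 | 44.3 | 5.4 |
| 15.0 | 48.2 | 0.6 |
| 40.0 | 33.7 | 0 |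

(standard deviation of a reading: 0.5 percentage points)

- on the list of suspects stand: intermediate <-> isomer of the product; intermediate <-> target; substrate + coupling partner -> intermediate + released group; coupling partner -> decomposition product

1. the best time, 4.0 d at the latest, for target
2. the amount of target, in percent of the substrate charged, at that time
3. earliest time at which at least nineteen twentieths of that best amount are there, in d
4. latest time at which they still are, in d

**The clock.** Let a be the substrate left, as a share of its charge, b the partner left, as a share of its own charge, and e the equivalents. One partner goes with each substrate, so b = (e − 1 + a)/e, and ln(b/a) then rises in a straight line with time t. The reading at 3.00 h gives 0.267 h⁻¹ for its slope s, which I call the clearing rate: the rate constant times the partner's excess concentration. Solved, a = (e − 1)/(e·exp(s·t) − 1). At 8.00 h this gives 5.63%, against a reading of 5.4%.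

**Two limits.** With the partner held at its charge (pseudo-first-order), I reckon substrate falling at 0.600 h⁻¹. With the partner held at its excess, 44.4% of its charge, the rate is s itself. The read rates lie between: the first is slower than the upper limit, and the second is faster than the lower one.

**The forecast.** It expects 49.3% at 0.5 d, with a window from 0.39 d to 0.7 d, and it holds that “the intermediate builds up and then drains”. My clock speaks of substrate only, and puts 1.85% left at that time.

**The result.** The larch flask gives 48.8% at 0.558 d, and its window runs from 0.390 d to 0.817 d, closing later than the forecast's. Substrate stands at 1.24% at that best time, and the clock gives 1.27%.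

    intermediate ⇌ isomer of the product (K = 110, k = 0.0860 h⁻¹)
    intermediate ⇌ target (K = 3.00, k = 0.200 h⁻¹)
    substrate + coupling partner → intermediate + released group (k = 1.60 M⁻¹ h⁻¹)
    coupling partner → decomposition product (k = 2.00 × 10⁻⁴ h⁻¹)

**Second flask.** In the neighbouring flask with 0.450 equiv of coupling partner, the excess changes sign, so the clearing rate scales to −0.183 h⁻¹. The same formula then gives 55.0% of substrate at 4.0 d. With 0% of the partner left, it is the limiting reagent there, and that flask holds 55.0% of substrate.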